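**Plan**
- Cuts: O1–C8a of unit T (aryl–oxygen bond, Pd), O1–C2 of units M and B, the interflavan bonds C4(T)–C8(M) and C4(M)–C8(B), and in every unit C3–C4 (aldol) and C2–aryl (Grignard). T, M, B are the upper, middle and 3,4-diol flavan units.
- Feature used: in ring C of unit T, O1–C8a joins the ring oxygen to an aromatic carbon of ring A and is the only ring bond that ends on no stereocentre. C2, C3 and C4 are therefore fixed on an open chain and the pyran is closed there from the C2 hydroxyl and a C8a bromide.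
- Forward, unit T: glycolate aldol on the ring A aldehyde, ester tether to 3,5-bis(benzyloxy)phenol, Friedel–Crafts closure to a dihydrocoumarin (makes C4–C8), aryl Grignard on the lactol, then Pd closure of ring C.
- Forward, units M and B: the phenol set free is formylated and carries unit M (same aldol and tether sequence, ring C closed by hemiketal reduction), then unit B (aldol, Weinreb ketone, Mitsunobu closure); twelve benzyl ethers come off last.
- Stereochemistry: C3 of each unit from Evans syn aldols ((S)-4-benzyl auxiliary for T, (R)-4-benzyl for M, (S)-4-isopropyl for B). C4 of T and M from the trans-selective tethered Friedel–Crafts step, C4 of B from the syn aldol. C2 from chelation-controlled Grignard addition (T), hydride delivery to the cyclic oxocarbenium ion (M), and chelation-controlled reduction followed by Mitsunobu inversion (B).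

Key step: step 11

Remark 1: T-yl = (2S,3S)-3,5,7-tris(benzyloxy)-2-[4-(benzyloxy)phenyl]chroman-4-yl bonded through C4 on the face of its 2-aryl and 3-benzyloxy groups (all-cis unit T); MT-yl = (2R,3R)-3,5,7-tris(benzyloxy)-2-[4-(benzyloxy)phenyl]-8-(T-yl)chroman-4-yl bonded in the same all-cis sense (units M and T).
Remark 2: the CIP letter at C4 of a flavan unit changes with the protecting groups on the neighbouring ring, so in the larger intermediates this centre is given as cis or trans to the C3 oxygen; 4-(benzyloxy)phenylmagnesium bromide (16) is taken as the commercial THF solution.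

**Unit T**

Step 1
Reactants: 1 5-bromoresorcinol
Product: 2 1,3-bis(benzyloxy)-5-bromobenzene
Conditions: BnBr, K2CO3, DMF, 60 °C
Reagents that add atoms: benzyl bromide (BrCc1ccccc1)
Why: Williamson etherification of both phenols with a benzylic halide and carbonate is routine and should leave the aryl bromide untouched.

Step 2
Reactants: 2 1,3-bis(benzyloxy)-5-bromobenzene
Product: 4 2,4-bis(benzyloxy)-6-bromobenzaldehyde, via iminium chloride 3 (not isolated)
Conditions: POCl3, DMF, 0 to 70 °C; then H2O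
Reagents that add atoms: N,N-dimethylformamide (CN(C)C=O); water (O)
Why: Vilsmeier–Haack formylation should attack the carbon para to one benzyloxy group and ortho to the other, which is preferred over the carbon flanked by both ethers, and hydrolysis of the iminium salt should give the aldehyde.

Step 3
Reactants: 5 (S)-4-benzyl-1,3-oxazolidin-2-one; 6 (benzyloxy)acetyl chloride
Product: 7 (S)-4-benzyl-3-[(benzyloxy)acetyl]-1,3-oxazolidin-2-one
Conditions: Et3N, DMAP (cat.), CH2Cl2, 0 °C to rt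
Reagents that add atoms: none
Why: DMAP-catalysed N-acylation of the oxazolidinone with the acid chloride is a standard entry to Evans glycolate imides and touches no stereocentre.

Step 4
Reactants: 4 2,4-bis(benzyloxy)-6-bromobenzaldehyde; 7 (S)-glycolate imide
Product: 9 (4S)-4-benzyl-3-{(2S,3R)-2-(benzyloxy)-3-[2,4-bis(benzyloxy)-6-bromophenyl]-3-hydroxypropanoyl}-1,3-oxazolidin-2-one, via boron enolate 8 (not isolated)
Conditions: 7, Bu2BOTf, i-Pr2NEt, CH2Cl2, −78 to 0 °C; then 4, −78 to 0 °C; pH 7 buffer, MeOH, H2O2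
Reagents that add atoms: none
Why: Evans syn aldol reaction, in which the (Z)-boron enolate should add through a chair Zimmerman–Traxler transition state on the face away from the auxiliary benzyl group, setting the α-carbon (2S, the later C3 of unit T) and the syn carbinol (3R).

Step 5
Reactants: 9 syn aldol adduct
Product: 11 (2S,3R)-2-(benzyloxy)-3-[2,4-bis(benzyloxy)-6-bromophenyl]-3-hydroxypropanoic acid, via peroxy acid 10 (not isolated)
Conditions: LiOH, H2O2, THF/H2O, 0 °C; then Na2SO3; then 1 M HCl to pH 3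
Reagents that add atoms: hydrogen peroxide (OO)
Why: Lithium hydroperoxide hydrolysis should cleave the exocyclic imide carbonyl at a temperature low enough to avoid retro-aldol cleavage, and sulfite should reduce the peroxy acid to the acid with both stereocentres intact.

Step 6
Reactants: 11 hydroxy acid; 12 3,5-bis(benzyloxy)phenol
Product: 13 3,5-bis(benzyloxy)phenyl (2S,3R)-2-(benzyloxy)-3-[2,4-bis(benzyloxy)-6-bromophenyl]-3-hydroxypropanoate
Conditions: DCC, DMAP (cat.), CH2Cl2, 0 °C to rt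
Reagents that add atoms: none
Why: Steglich esterification should acylate the phenol much faster than the hindered benzylic hydroxyl and so tether the phloroglucinol ring of unit M to the carboxyl carbon.

Step 7
Reactants: 13 aryl ester
Product: 14 (3S,4S)-3,5,7-tris(benzyloxy)-4-[2,4-bis(benzyloxy)-6-bromophenyl]chroman-2-one (3,4-trans)
Conditions: Sc(OTf)3 (10 mol %), CH2Cl2, 4 Å MS, −20 °C
Reagents that add atoms: none
Why: Intramolecular Friedel–Crafts alkylation, in which the benzylic cation stabilised by the ortho and para benzyloxy groups should be captured by the tethered arene only at the carbon ortho to the ester oxygen, and allylic 1,3-strain with the doubly ortho-substituted ring should hold the C3 hydrogen in the cation plane so that the arene adds anti to the benzyloxy group, setting C4 trans to C3 in the lactone (cis in the later flavan, whose ring closes on the other aryl group).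

Step 8
Reactants: 14 lactone
Product: 15 (3S,4S)-3,5,7-tris(benzyloxy)-4-[2,4-bis(benzyloxy)-6-bromophenyl]chroman-2-ol (lactol; both anomers)
Conditions: i-Bu2AlH, CH2Cl2, −78 °C
Reagents that add atoms: none
Why: Partial reduction of a lactone by diisobutylaluminium hydride at −78 °C should stop at the lactol, a masked α-benzyloxy aldehyde, without touching C3 or C4.

Step 9
Reactants: 15 lactol; 16 4-(benzyloxy)phenylmagnesium bromide
Product: 17 (1S,2S,3S)-2-(benzyloxy)-1-[4-(benzyloxy)phenyl]-3-[2,4-bis(benzyloxy)-6-bromophenyl]-3-[2,4-bis(benzyloxy)-6-hydroxyphenyl]propan-1-ol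
Conditions: 16 (4 equiv, THF solution), CH2Cl2, −78 to −20 °C; aq NH4Cl
Reagents that add atoms: none
Why: Chelation-controlled Grignard addition, in which the first equivalent should open the lactol to the magnesium phenoxide aldehyde and the aryl group should then add to the five-membered magnesium chelate of the aldehyde and the α-benzyloxy oxygen from the face away from the diarylmethyl group, giving the 1,2-syn alcohol (C1, the later C2 of unit T).

Step 10
Reactants: 17 phenol diol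
Product: 18 (1S,2S,3S)-2-(benzyloxy)-1-[4-(benzyloxy)phenyl]-3-[2,4-bis(benzyloxy)-6-bromophenyl]-3-[2,4-bis(benzyloxy)-6-(methoxymethoxy)phenyl]propan-1-ol
Conditions: MOMCl, K2CO3, acetone, rt
Reagents that add atoms: chloromethyl methyl ether (COCCl)
Why: O-Alkylation of the phenoxide, since K2CO3 should deprotonate only the phenol, so the MOM group goes on the phenolic oxygen and the secondary alcohol stays free.

Step 11
Reactants: 18 open-chain bromo alcohol
Product: 19 (2S,3S,4R)-3,5,7-tris(benzyloxy)-2-[4-(benzyloxy)phenyl]-4-[2,4-bis(benzyloxy)-6-(methoxymethoxy)phenyl]chromane (all-cis; benzylated unit T on ring A of unit M)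
Conditions: Pd(OAc)2 (5 mol %), 2-(di-tert-butylphosphino)-1,1'-binaphthyl (6 mol %), Cs2CO3, toluene, 80 °C
Reagents that add atoms: none
Why: Oxidative addition of the zerovalent palladium–phosphine complex (formed from Pd(OAc)2) into the C8a–Br bond of ring A, exchange of bromide for the caesium C2 alkoxide and C–O reductive elimination from the six-membered aryl(alkoxo)palladium chelate should give the chroman. The closest known reaction is the intramolecular palladium-catalysed etherification of 3-(2-bromoaryl)propanols with bulky dialkylbiaryl phosphines (Buchwald-type C–O coupling), which is established for secondary alcohols. Ring C closes through O1–C8a, a 6-exo closure onto the aromatic carbon, and this is the one ring bond that ends on no stereocentre. No stereocentre is formed; C2, C3 and C4 keep the configurations set in steps 9, 4 and 7 because no bond to them is made or broken and Cs2CO3 is too weak a base to epimerise them. The step needs C–O reductive elimination to be faster than β-hydride elimination to the C2 ketone, which the bulky electron-rich binaphthyl phosphine favours, and it needs a single nucleophile, which is secured because the phenol on ring A of unit M is a MOM ether and the C3 oxygen a benzyl ether, so only the C2 hydroxyl can bind palladium and a five-membered closure is excluded.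

Step 12
Reactants: 19 MOM ether
Product: 20 3,5-bis(benzyloxy)-2-(T-yl)phenol
Conditions: HCl (cat.), MeOH/THF, 45 °C
Reagents that add atoms: none
Why: Acid-catalysed acetal exchange should remove the phenolic MOM group as dimethoxymethane under conditions too mild to ionise the benzyl ethers or the C4–aryl bond.

**Unit M**

Step 13
Reactants: 20 phenol
Product: 21 4,6-bis(benzyloxy)-2-hydroxy-3-(T-yl)benzaldehyde
Conditions: MgCl2, Et3N, (CH2O)n, THF, reflux
Reagents that add atoms: formaldehyde, used as paraformaldehyde (C=O)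
Why: Magnesium-mediated ortho-formylation of phenols (Casnati–Skattebøl) should deliver formaldehyde within the magnesium phenoxide to the only free ortho carbon, the later C4a of unit M, and a second formaldehyde should oxidise the benzylic alkoxide to the aldehyde.

Step 14
Reactants: 21 salicylaldehyde
Product: 22 2-(allyloxy)-4,6-bis(benzyloxy)-3-(T-yl)benzaldehyde
Conditions: allyl bromide, K2CO3, DMF, 50 °C
Reagents that add atoms: allyl bromide (C=CCBr)
Why: Williamson allylation should mask the phenol, the later O1 of unit M, with a group that survives boron enolates, peroxide, Lewis acid and Grignard reagents and leaves under neutral conditions.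

Step 15
Reactants: 23 (R)-4-benzyl-1,3-oxazolidin-2-one; 6 (benzyloxy)acetyl chloride
Product: 24 (R)-4-benzyl-3-[(benzyloxy)acetyl]-1,3-oxazolidin-2-one
Conditions: Et3N, DMAP (cat.), CH2Cl2, 0 °C to rt
Reagents that add atoms: none
Why: The same N-acylation as in step 3 should give the enantiomeric glycolate imide needed for unit M.

Step 16
Reactants: 22 aldehyde; 24 (R)-glycolate imide
Product: 26 (4R)-4-benzyl-3-{(2R,3S)-3-[2-(allyloxy)-4,6-bis(benzyloxy)-3-(T-yl)phenyl]-2-(benzyloxy)-3-hydroxypropanoyl}-1,3-oxazolidin-2-one, via boron enolate 25 (not isolated)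
Conditions: 24, Bu2BOTf, i-Pr2NEt, CH2Cl2, −78 to 0 °C; then 22, −78 to 0 °C; pH 7 buffer, MeOH, H2O2
Reagents that add atoms: none
Why: Evans syn aldol reaction with the (R)-auxiliary, whose reagent control should override the remote unit T and set the α-carbon (2R, the later C3 of unit M) in the sense opposite to step 4.

Step 17
Reactants: 26 syn aldol adduct
Product: 28 (2R,3S)-3-[2-(allyloxy)-4,6-bis(benzyloxy)-3-(T-yl)phenyl]-2-(benzyloxy)-3-hydroxypropanoic acid, via peroxy acid 27 (not isolated)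
Conditions: LiOH, H2O2, THF/H2O, 0 °C; then Na2SO3; then 1 M HCl to pH 3
Reagents that add atoms: hydrogen peroxide (OO)
Why: Lithium hydroperoxide hydrolysis of the imide as in step 5 should leave the allyl and benzyl ethers and the isolated alkene untouched.

Step 18
Reactants: 28 hydroxy acid; 12 3,5-bis(benzyloxy)phenol
Product: 29 3,5-bis(benzyloxy)phenyl (2R,3S)-3-[2-(allyloxy)-4,6-bis(benzyloxy)-3-(T-yl)phenyl]-2-(benzyloxy)-3-hydroxypropanoate
Conditions: DCC, DMAP (cat.), CH2Cl2, 0 °C to rt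
Reagents that add atoms: none
Why: Steglich esterification should tether the phloroglucinol ring of unit B to the carboxyl carbon, the later C2 of unit M.

Step 19
Reactants: 29 aryl ester
Product: 30 (3R)-4-[2-(allyloxy)-4,6-bis(benzyloxy)-3-(T-yl)phenyl]-3,5,7-tris(benzyloxy)chroman-2-one (3,4-trans)
Conditions: Sc(OTf)3 (10 mol %), CH2Cl2, 4 Å MS, −20 °C
Reagents that add atoms: none
Why: Intramolecular Friedel–Crafts alkylation as in step 7, in which the benzylic cation on ring A of unit M should be captured by the tethered arene ortho to the ester oxygen and anti to the C3 benzyloxy group, forming the C4(M)–C8(B) bond and setting C4 of unit M (trans in this lactone, hence cis to C3 once ring C of unit M is closed on the other ring).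

Step 20
Reactants: 30 lactone; 16 4-(benzyloxy)phenylmagnesium bromide
Product: 31 (2R)-3-[2-(allyloxy)-4,6-bis(benzyloxy)-3-(T-yl)phenyl]-2-(benzyloxy)-1-[4-(benzyloxy)phenyl]-3-[2,4-bis(benzyloxy)-6-hydroxyphenyl]propan-1-one (C3 as C4 of 30)
Conditions: 16 (1.2 equiv), THF, −78 °C; aq NH4Cl at −78 °C
Reagents that add atoms: none
Why: Addition of one aryl Grignard equivalent to a lactone, where the magnesium hemiketal, held as a chelate by the C3 benzyloxy group, should survive at −78 °C until the quench and then open to the aryl ketone and the free phenol of ring A of unit B.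

Step 21
Reactants: 31 keto phenol
Product: 32 (2R)-3-[2-(allyloxy)-4,6-bis(benzyloxy)-3-(T-yl)phenyl]-2-(benzyloxy)-1-[4-(benzyloxy)phenyl]-3-[2,4-bis(benzyloxy)-6-(tert-butyldimethylsilyloxy)phenyl]propan-1-one
Conditions: TBSCl, imidazole, DMF, rt
Reagents that add atoms: tert-butyl(chloro)dimethylsilane (CC(C)(C)[Si](C)(C)Cl)
Why: Silylation of the phenol should block the one hydroxyl that could also close a hemiketal on the ketone, so that only the oxygen on ring A of unit M can do so later.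

Step 22
Reactants: 32 allyl ether
Product: 33 (2R)-2-(benzyloxy)-1-[4-(benzyloxy)phenyl]-3-[2,4-bis(benzyloxy)-6-(tert-butyldimethylsilyloxy)phenyl]-3-[4,6-bis(benzyloxy)-2-hydroxy-3-(T-yl)phenyl]propan-1-one
Conditions: Pd(PPh3)4 (5 mol %), morpholine, THF, rt
Reagents that add atoms: none
Why: Tsuji–Trost deallylation, in which zerovalent palladium should ionise the allyl aryl ether and morpholine trap the allyl complex, freeing the phenol under neutral conditions that do not epimerise the α-benzyloxy ketone.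

Step 23
Reactants: 33 keto phenol
Product: 35 (2R,3R)-3,5,7-tris(benzyloxy)-2-[4-(benzyloxy)phenyl]-4-[2,4-bis(benzyloxy)-6-(tert-butyldimethylsilyloxy)phenyl]-8-(T-yl)chromane (all-cis), via cyclic hemiketal 34 (not isolated)
Conditions: Et3SiH, CF3CO2H, CH2Cl2, −40 to 0 °C
Reagents that add atoms: none
Why: Ionic hydrogenation of a cyclic hemiketal (reductive etherification, as in C-aryl glycoside synthesis), in which acid should ionise the hemiketal to the 2-aryl oxocarbenium ion of ring C and the silane deliver hydride to the face opposite the cis-disposed 3-benzyloxy and 4-aryl groups, closing O1–C2 of unit M and setting C2 all-cis.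

Step 24
Reactants: 35 silyl ether
Product: 36 3,5-bis(benzyloxy)-2-(MT-yl)phenol
Conditions: Bu4NF, AcOH, THF, 0 °C
Reagents that add atoms: none
Why: Fluoride desilylation should cleave the aryl silyl ether selectively while acetic acid buffers the phenoxide.

**Unit B**

Step 25
Reactants: 36 phenol
Product: 37 4,6-bis(benzyloxy)-2-hydroxy-3-(MT-yl)benzaldehyde
Conditions: MgCl2, Et3N, (CH2O)n, THF, reflux
Reagents that add atoms: formaldehyde, used as paraformaldehyde (C=O)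
Why: Magnesium-mediated ortho-formylation as in step 13 should put the aldehyde carbon, the later C4 of unit B, on the only free ortho position of the phenol.

Step 26
Reactants: 37 salicylaldehyde
Product: 38 2-(allyloxy)-4,6-bis(benzyloxy)-3-(MT-yl)benzaldehyde
Conditions: allyl bromide, K2CO3, DMF, 50 °C
Reagents that add atoms: allyl bromide (C=CCBr)
Why: Williamson allylation should protect the phenol, the later O1 of unit B, for the aldol and organometallic steps.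

Step 27
Reactants: 39 (S)-4-isopropyl-1,3-oxazolidin-2-one; 6 (benzyloxy)acetyl chloride
Product: 40 (S)-3-[(benzyloxy)acetyl]-4-isopropyl-1,3-oxazolidin-2-one
Conditions: Et3N, DMAP (cat.), CH2Cl2, 0 °C to rt
Reagents that add atoms: none
Why: The same N-acylation as in step 3 should give the valinol-derived glycolate imide, which directs aldol additions in the same sense as the (S)-4-benzyl imide and whose aldol adducts are established substrates for aluminium amide transamination.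

Step 28
Reactants: 38 aldehyde; 40 (S)-4-isopropyl glycolate imide
Product: 42 (4S)-3-{(2S,3R)-3-[2-(allyloxy)-4,6-bis(benzyloxy)-3-(MT-yl)phenyl]-2-(benzyloxy)-3-hydroxypropanoyl}-4-isopropyl-1,3-oxazolidin-2-one, via boron enolate 41 (not isolated)
Conditions: 40, Bu2BOTf, i-Pr2NEt, CH2Cl2, −78 to 0 °C; then 38, −78 to 0 °C; pH 7 buffer, MeOH, H2O2
Reagents that add atoms: none
Why: Evans syn aldol reaction, in which the (Z)-dibutylboron enolate should add through a chair Zimmerman–Traxler transition state on the face away from the auxiliary isopropyl group, setting both the α-carbon (the later C3 of unit B) and the carbinol carbon (the later C4), whose syn relation in the chain is the 3,4-trans relation of the flavan-3,4-diol.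

Step 29
Reactants: 42 syn aldol adduct
Product: 43 (2S,3R)-3-[2-(allyloxy)-4,6-bis(benzyloxy)-3-(MT-yl)phenyl]-2-(benzyloxy)-3-hydroxy-N-methoxy-N-methylpropanamide
Conditions: Me(MeO)NH·HCl, AlMe3, CH2Cl2, −20 to 0 °C
Reagents that add atoms: N,O-dimethylhydroxylamine hydrochloride (CNOC.Cl)
Why: Weinreb transamination of the aldol imide by the aluminium amide should be assisted by the free β-hydroxyl and release the auxiliary without epimerising the α-carbon.

Step 30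
Reactants: 43 Weinreb amide
Product: 44 (2S,3R)-3-[2-(allyloxy)-4,6-bis(benzyloxy)-3-(MT-yl)phenyl]-2-(benzyloxy)-3-(tert-butyldimethylsilyloxy)-N-methoxy-N-methylpropanamide
Conditions: TBSOTf, 2,6-lutidine, CH2Cl2, −78 °C
Reagents that add atoms: tert-butyldimethylsilyl trifluoromethanesulfonate (CC(C)(C)[Si](C)(C)OS(=O)(=O)C(F)(F)F)
Why: Silylation with the silyl triflate and a hindered base should protect the benzylic C4 oxygen as an ether that cannot chelate in the next two steps.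

Step 31
Reactants: 44 silyl ether; 16 4-(benzyloxy)phenylmagnesium bromide
Product: 45 (2S,3R)-3-[2-(allyloxy)-4,6-bis(benzyloxy)-3-(MT-yl)phenyl]-2-(benzyloxy)-1-[4-(benzyloxy)phenyl]-3-(tert-butyldimethylsilyloxy)propan-1-one
Conditions: 16 (3 equiv), THF, −20 to 0 °C; aq NH4Cl
Reagents that add atoms: none
Why: Weinreb ketone synthesis, in which the chelated tetrahedral magnesium intermediate should prevent a second addition and collapse to the aryl ketone on work-up.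

Step 32
Reactants: 45 ketone
Product: 46 1,2-anti-3-[2-(allyloxy)-4,6-bis(benzyloxy)-3-(MT-yl)phenyl]-2-(benzyloxy)-1-[4-(benzyloxy)phenyl]-3-(tert-butyldimethylsilyloxy)propan-1-ol (C2 and C3 as in 45)
Conditions: Zn(BH4)2, Et2O, −30 °C
Reagents that add atoms: none
Why: Chelation-controlled reduction, in which zinc should bind the ketone and the α-benzyloxy oxygen and hydride enter from the face away from the C3 chain, giving the 1,2-anti alcohol at the later C2 of unit B.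

Step 33
Reactants: 46 allyl ether
Product: 47 1,2-anti-2-(benzyloxy)-1-[4-(benzyloxy)phenyl]-3-[4,6-bis(benzyloxy)-2-hydroxy-3-(MT-yl)phenyl]-3-(tert-butyldimethylsilyloxy)propan-1-ol
Conditions: Pd(PPh3)4 (5 mol %), morpholine, THF, rt
Reagents that add atoms: none
Why: Tsuji–Trost deallylation as in step 22 should free the phenol without affecting the silyl and benzyl ethers.

Step 34
Reactants: 47 phenol alcohol
Product: 48 (2S)-3,5,7-tris(benzyloxy)-2-[4-(benzyloxy)phenyl]-4-(tert-butyldimethylsilyloxy)-8-(MT-yl)chromane (2,3-cis-3,4-trans)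
Conditions: PPh3, DIAD, toluene, 0 °C
Reagents that add atoms: none
Why: Intramolecular Mitsunobu etherification, in which the phenol should displace the oxyphosphonium group at the benzylic carbon with inversion, closing O1–C2 of unit B and turning the 1,2-anti alcohol into the 2,3-cis flavan.

Step 35
Reactants: 48 silyl ether
Product: 49 (2S)-3,5,7-tris(benzyloxy)-2-[4-(benzyloxy)phenyl]-8-(MT-yl)chroman-4-ol (2,3-cis-3,4-trans)
Conditions: Bu4NF, AcOH, THF, rt
Reagents that add atoms: none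
Why: Fluoride desilylation should free the C4 hydroxyl of unit B under nearly neutral conditions that do not ionise this benzylic position.

Step 36
Reactants: 49 dodecabenzyl ether
Product: 50 CNP0159291.1
Conditions: H2 (1 atm), Pd(OH)2/C, THF/MeOH, rt
Reagents that add atoms: none
Why: Hydrogenolysis of the twelve benzyl ethers over Pd(OH)2 on carbon under neutral conditions is the usual last step for proanthocyanidins and should be stopped as soon as the ethers are gone so that the benzylic C4 hydroxyl of unit B survives.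

**Compound list**

1 | 5-bromoresorcinol | Oc1cc(O)cc(Br)c1 | starting material
2 | 1,3-bis(benzyloxy)-5-bromobenzene | Brc1cc(OCc9ccccc9)cc(OCc9ccccc9)c1 | intermediate
3 | N-{[2,4-bis(benzyloxy)-6-bromophenyl]methylidene}-N-methylmethanaminium chloride | C[N+](C)=Cc1c(Br)cc(OCc9ccccc9)cc1OCc9ccccc9.[Cl-] | intermediate (not isolated)
4 | 2,4-bis(benzyloxy)-6-bromobenzaldehyde | O=Cc1c(Br)cc(OCc9ccccc9)cc1OCc9ccccc9 | intermediate
5 | (S)-4-benzyl-1,3-oxazolidin-2-one | O=C1N[C@@H](Cc2ccccc2)CO1 | starting material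
6 | (benzyloxy)acetyl chloride | O=C(Cl)COCc1ccccc1 | starting material
7 | (S)-4-benzyl-3-[(benzyloxy)acetyl]-1,3-oxazolidin-2-one | O=C(COCc1ccccc1)N1[C@@H](Cc2ccccc2)COC1=O | intermediate
8 | (Z)-dibutylboron enolate of 7 | CCCCB(CCCC)O/C(=C\OCc1ccccc1)N1[C@@H](Cc2ccccc2)COC1=O | intermediate (not isolated)
9 | (4S)-4-benzyl-3-{(2S,3R)-2-(benzyloxy)-3-[2,4-bis(benzyloxy)-6-bromophenyl]-3-hydroxypropanoyl}-1,3-oxazolidin-2-one | O=C([C@@H](OCc9ccccc9)[C@H](O)c1c(Br)cc(OCc9ccccc9)cc1OCc9ccccc9)N1[C@@H](Cc2ccccc2)COC1=O | intermediate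
10 | (2S,3R)-2-(benzyloxy)-3-[2,4-bis(benzyloxy)-6-bromophenyl]-3-hydroxypropaneperoxoic acid | OOC(=O)[C@@H](OCc9ccccc9)[C@H](O)c1c(Br)cc(OCc9ccccc9)cc1OCc9ccccc9 | intermediate (not isolated)
11 | (2S,3R)-2-(benzyloxy)-3-[2,4-bis(benzyloxy)-6-bromophenyl]-3-hydroxypropanoic acid | OC(=O)[C@@H](OCc9ccccc9)[C@H](O)c1c(Br)cc(OCc9ccccc9)cc1OCc9ccccc9 | intermediate
12 | 3,5-bis(benzyloxy)phenol | Oc1cc(OCc9ccccc9)cc(OCc9ccccc9)c1 | starting material
13 | 3,5-bis(benzyloxy)phenyl (2S,3R)-2-(benzyloxy)-3-[2,4-bis(benzyloxy)-6-bromophenyl]-3-hydroxypropanoate | O=C(Oc1cc(OCc9ccccc9)cc(OCc9ccccc9)c1)[C@@H](OCc9ccccc9)[C@H](O)c1c(Br)cc(OCc9ccccc9)cc1OCc9ccccc9 | intermediate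
14 | (3S,4S)-3,5,7-tris(benzyloxy)-4-[2,4-bis(benzyloxy)-6-bromophenyl]chroman-2-one (3,4-trans) | O=C1Oc2cc(OCc9ccccc9)cc(OCc9ccccc9)c2[C@@H](c4c(OCc9ccccc9)cc(OCc9ccccc9)cc4Br)[C@@H]1OCc9ccccc9 | intermediate
15 | (3S,4S)-3,5,7-tris(benzyloxy)-4-[2,4-bis(benzyloxy)-6-bromophenyl]chroman-2-ol (both anomers) | OC1Oc2cc(OCc9ccccc9)cc(OCc9ccccc9)c2[C@@H](c4c(OCc9ccccc9)cc(OCc9ccccc9)cc4Br)[C@@H]1OCc9ccccc9 | intermediate
16 | 4-(benzyloxy)phenylmagnesium bromide | Br[Mg]c1ccc(OCc2ccccc2)cc1 | starting material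
17 | (1S,2S,3S)-2-(benzyloxy)-1-[4-(benzyloxy)phenyl]-3-[2,4-bis(benzyloxy)-6-bromophenyl]-3-[2,4-bis(benzyloxy)-6-hydroxyphenyl]propan-1-ol | Oc1cc(OCc9ccccc9)cc(OCc9ccccc9)c1[C@@H](c4c(OCc9ccccc9)cc(OCc9ccccc9)cc4Br)[C@H](OCc9ccccc9)[C@@H](O)c4ccc(OCc9ccccc9)cc4 | intermediate
18 | (1S,2S,3S)-2-(benzyloxy)-1-[4-(benzyloxy)phenyl]-3-[2,4-bis(benzyloxy)-6-bromophenyl]-3-[2,4-bis(benzyloxy)-6-(methoxymethoxy)phenyl]propan-1-ol | COCOc1cc(OCc9ccccc9)cc(OCc9ccccc9)c1[C@@H](c4c(OCc9ccccc9)cc(OCc9ccccc9)cc4Br)[C@H](OCc9ccccc9)[C@@H](O)c4ccc(OCc9ccccc9)cc4 | intermediate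
19 | (2S,3S,4R)-3,5,7-tris(benzyloxy)-2-[4-(benzyloxy)phenyl]-4-[2,4-bis(benzyloxy)-6-(methoxymethoxy)phenyl]chromane (all-cis) | COCOc1cc(OCc9ccccc9)cc(OCc9ccccc9)c1[C@H]3c4c(OCc9ccccc9)cc(OCc9ccccc9)cc4O[C@@H](c4ccc(OCc9ccccc9)cc4)[C@H]3OCc9ccccc9 | intermediate
20 | 3,5-bis(benzyloxy)-2-(T-yl)phenol | Oc1cc(OCc9ccccc9)cc(OCc9ccccc9)c1[C@H]3c4c(OCc9ccccc9)cc(OCc9ccccc9)cc4O[C@@H](c4ccc(OCc9ccccc9)cc4)[C@H]3OCc9ccccc9 | intermediate
21 | 4,6-bis(benzyloxy)-2-hydroxy-3-(T-yl)benzaldehyde | Oc1c(C=O)c(OCc9ccccc9)cc(OCc9ccccc9)c1[C@H]3c4c(OCc9ccccc9)cc(OCc9ccccc9)cc4O[C@@H](c4ccc(OCc9ccccc9)cc4)[C@H]3OCc9ccccc9 | intermediate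
22 | 2-(allyloxy)-4,6-bis(benzyloxy)-3-(T-yl)benzaldehyde | C=CCOc1c(C=O)c(OCc9ccccc9)cc(OCc9ccccc9)c1[C@H]3c4c(OCc9ccccc9)cc(OCc9ccccc9)cc4O[C@@H](c4ccc(OCc9ccccc9)cc4)[C@H]3OCc9ccccc9 | intermediate
23 | (R)-4-benzyl-1,3-oxazolidin-2-one | O=C1N[C@H](Cc2ccccc2)CO1 | starting material
24 | (R)-4-benzyl-3-[(benzyloxy)acetyl]-1,3-oxazolidin-2-one | O=C(COCc1ccccc1)N1[C@H](Cc2ccccc2)COC1=O | intermediate
25 | (Z)-dibutylboron enolate of 24 | CCCCB(CCCC)O/C(=C\OCc1ccccc1)N1[C@H](Cc2ccccc2)COC1=O | intermediate (not isolated)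
26 | (4R)-4-benzyl-3-{(2R,3S)-3-[2-(allyloxy)-4,6-bis(benzyloxy)-3-(T-yl)phenyl]-2-(benzyloxy)-3-hydroxypropanoyl}-1,3-oxazolidin-2-one | O=C([C@H](OCc9ccccc9)[C@@H](O)c5c(OCC=C)c([C@H]3c4c(OCc9ccccc9)cc(OCc9ccccc9)cc4O[C@@H](c4ccc(OCc9ccccc9)cc4)[C@H]3OCc9ccccc9)c(OCc9ccccc9)cc5OCc9ccccc9)N1[C@H](Cc2ccccc2)COC1=O | intermediate
27 | (2R,3S)-3-[2-(allyloxy)-4,6-bis(benzyloxy)-3-(T-yl)phenyl]-2-(benzyloxy)-3-hydroxypropaneperoxoic acid | OOC(=O)[C@H](OCc9ccccc9)[C@@H](O)c5c(OCC=C)c([C@H]3c4c(OCc9ccccc9)cc(OCc9ccccc9)cc4O[C@@H](c4ccc(OCc9ccccc9)cc4)[C@H]3OCc9ccccc9)c(OCc9ccccc9)cc5OCc9ccccc9 | intermediate (not isolated)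
28 | (2R,3S)-3-[2-(allyloxy)-4,6-bis(benzyloxy)-3-(T-yl)phenyl]-2-(benzyloxy)-3-hydroxypropanoic acid | OC(=O)[C@H](OCc9ccccc9)[C@@H](O)c5c(OCC=C)c([C@H]3c4c(OCc9ccccc9)cc(OCc9ccccc9)cc4O[C@@H](c4ccc(OCc9ccccc9)cc4)[C@H]3OCc9ccccc9)c(OCc9ccccc9)cc5OCc9ccccc9 | intermediate
29 | 3,5-bis(benzyloxy)phenyl (2R,3S)-3-[2-(allyloxy)-4,6-bis(benzyloxy)-3-(T-yl)phenyl]-2-(benzyloxy)-3-hydroxypropanoate | O=C(Oc1cc(OCc9ccccc9)cc(OCc9ccccc9)c1)[C@H](OCc9ccccc9)[C@@H](O)c5c(OCC=C)c([C@H]3c4c(OCc9ccccc9)cc(OCc9ccccc9)cc4O[C@@H](c4ccc(OCc9ccccc9)cc4)[C@H]3OCc9ccccc9)c(OCc9ccccc9)cc5OCc9ccccc9 | intermediate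
30 | (3R)-4-[2-(allyloxy)-4,6-bis(benzyloxy)-3-(T-yl)phenyl]-3,5,7-tris(benzyloxy)chroman-2-one (3,4-trans) | O=C1Oc2cc(OCc9ccccc9)cc(OCc9ccccc9)c2[C@H](c5c(OCC=C)c([C@H]3c4c(OCc9ccccc9)cc(OCc9ccccc9)cc4O[C@@H](c4ccc(OCc9ccccc9)cc4)[C@H]3OCc9ccccc9)c(OCc9ccccc9)cc5OCc9ccccc9)[C@H]1OCc9ccccc9 | intermediate
31 | (2R)-3-[2-(allyloxy)-4,6-bis(benzyloxy)-3-(T-yl)phenyl]-2-(benzyloxy)-1-[4-(benzyloxy)phenyl]-3-[2,4-bis(benzyloxy)-6-hydroxyphenyl]propan-1-one (C3 as C4 of 30) | Oc1cc(OCc9ccccc9)cc(OCc9ccccc9)c1[C@H](c5c(OCC=C)c([C@H]3c4c(OCc9ccccc9)cc(OCc9ccccc9)cc4O[C@@H](c4ccc(OCc9ccccc9)cc4)[C@H]3OCc9ccccc9)c(OCc9ccccc9)cc5OCc9ccccc9)[C@@H](OCc9ccccc9)C(=O)c6ccc(OCc9ccccc9)cc6 | intermediate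
32 | tert-butyldimethylsilyl ether of 31 at the phenol | CC(C)(C)[Si](C)(C)Oc1cc(OCc9ccccc9)cc(OCc9ccccc9)c1[C@H](c5c(OCC=C)c([C@H]3c4c(OCc9ccccc9)cc(OCc9ccccc9)cc4O[C@@H](c4ccc(OCc9ccccc9)cc4)[C@H]3OCc9ccccc9)c(OCc9ccccc9)cc5OCc9ccccc9)[C@@H](OCc9ccccc9)C(=O)c6ccc(OCc9ccccc9)cc6 | intermediate
33 | (2R)-2-(benzyloxy)-1-[4-(benzyloxy)phenyl]-3-[2,4-bis(benzyloxy)-6-(tert-butyldimethylsilyloxy)phenyl]-3-[4,6-bis(benzyloxy)-2-hydroxy-3-(T-yl)phenyl]propan-1-one | CC(C)(C)[Si](C)(C)Oc1cc(OCc9ccccc9)cc(OCc9ccccc9)c1[C@H](c5c(O)c([C@H]3c4c(OCc9ccccc9)cc(OCc9ccccc9)cc4O[C@@H](c4ccc(OCc9ccccc9)cc4)[C@H]3OCc9ccccc9)c(OCc9ccccc9)cc5OCc9ccccc9)[C@@H](OCc9ccccc9)C(=O)c6ccc(OCc9ccccc9)cc6 | intermediate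
34 | cyclic hemiketal of 33 (2-hydroxychromane closed from the phenol oxygen onto the ketone carbon; both C2 epimers) | O(Cc9ccccc9)c1ccc(C2(O)Oc3c(c(OCc9ccccc9)cc(OCc9ccccc9)c3[C@H]3c4c(OCc9ccccc9)cc(OCc9ccccc9)cc4O[C@@H](c4ccc(OCc9ccccc9)cc4)[C@H]3OCc9ccccc9)[C@@H](c3c(OCc9ccccc9)cc(OCc9ccccc9)cc3O[Si](C)(C)C(C)(C)C)[C@H]2OCc9ccccc9)cc1 | intermediate (not isolated)
35 | (2R,3R)-3,5,7-tris(benzyloxy)-2-[4-(benzyloxy)phenyl]-4-[2,4-bis(benzyloxy)-6-(tert-butyldimethylsilyloxy)phenyl]-8-(T-yl)chromane (all-cis) | O(Cc9ccccc9)c1ccc([C@H]2Oc3c(c(OCc9ccccc9)cc(OCc9ccccc9)c3[C@H]3c4c(OCc9ccccc9)cc(OCc9ccccc9)cc4O[C@@H](c4ccc(OCc9ccccc9)cc4)[C@H]3OCc9ccccc9)[C@@H](c3c(OCc9ccccc9)cc(OCc9ccccc9)cc3O[Si](C)(C)C(C)(C)C)[C@H]2OCc9ccccc9)cc1 | intermediate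
36 | 3,5-bis(benzyloxy)-2-(MT-yl)phenol | O(Cc9ccccc9)c1ccc([C@H]2Oc3c(c(OCc9ccccc9)cc(OCc9ccccc9)c3[C@H]3c4c(OCc9ccccc9)cc(OCc9ccccc9)cc4O[C@@H](c4ccc(OCc9ccccc9)cc4)[C@H]3OCc9ccccc9)[C@@H](c3c(OCc9ccccc9)cc(OCc9ccccc9)cc3O)[C@H]2OCc9ccccc9)cc1 | intermediate
37 | 4,6-bis(benzyloxy)-2-hydroxy-3-(MT-yl)benzaldehyde | O(Cc9ccccc9)c1ccc([C@H]2Oc3c(c(OCc9ccccc9)cc(OCc9ccccc9)c3[C@H]3c4c(OCc9ccccc9)cc(OCc9ccccc9)cc4O[C@@H](c4ccc(OCc9ccccc9)cc4)[C@H]3OCc9ccccc9)[C@@H](c3c(OCc9ccccc9)cc(OCc9ccccc9)c(C=O)c3O)[C@H]2OCc9ccccc9)cc1 | intermediate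
38 | 2-(allyloxy)-4,6-bis(benzyloxy)-3-(MT-yl)benzaldehyde | O(Cc9ccccc9)c1ccc([C@H]2Oc3c(c(OCc9ccccc9)cc(OCc9ccccc9)c3[C@H]3c4c(OCc9ccccc9)cc(OCc9ccccc9)cc4O[C@@H](c4ccc(OCc9ccccc9)cc4)[C@H]3OCc9ccccc9)[C@@H](c3c(OCc9ccccc9)cc(OCc9ccccc9)c(C=O)c3OCC=C)[C@H]2OCc9ccccc9)cc1 | intermediate
39 | (S)-4-isopropyl-1,3-oxazolidin-2-one | O=C1N[C@@H](C(C)C)CO1 | starting material
40 | (S)-3-[(benzyloxy)acetyl]-4-isopropyl-1,3-oxazolidin-2-one | O=C(COCc1ccccc1)N1[C@@H](C(C)C)COC1=O | intermediate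
41 | (Z)-dibutylboron enolate of 40 | CCCCB(CCCC)O/C(=C\OCc1ccccc1)N1[C@@H](C(C)C)COC1=O | intermediate (not isolated)
42 | (4S)-3-{(2S,3R)-3-[2-(allyloxy)-4,6-bis(benzyloxy)-3-(MT-yl)phenyl]-2-(benzyloxy)-3-hydroxypropanoyl}-4-isopropyl-1,3-oxazolidin-2-one | O(Cc9ccccc9)c1ccc([C@H]2Oc3c(c(OCc9ccccc9)cc(OCc9ccccc9)c3[C@H]3c4c(OCc9ccccc9)cc(OCc9ccccc9)cc4O[C@@H](c4ccc(OCc9ccccc9)cc4)[C@H]3OCc9ccccc9)[C@@H](c3c(OCc9ccccc9)cc(OCc9ccccc9)c([C@@H](O)[C@H](OCc9ccccc9)C(=O)N6[C@@H](C(C)C)COC6=O)c3OCC=C)[C@H]2OCc9ccccc9)cc1 | intermediate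
43 | (2S,3R)-3-[2-(allyloxy)-4,6-bis(benzyloxy)-3-(MT-yl)phenyl]-2-(benzyloxy)-3-hydroxy-N-methoxy-N-methylpropanamide | O(Cc9ccccc9)c1ccc([C@H]2Oc3c(c(OCc9ccccc9)cc(OCc9ccccc9)c3[C@H]3c4c(OCc9ccccc9)cc(OCc9ccccc9)cc4O[C@@H](c4ccc(OCc9ccccc9)cc4)[C@H]3OCc9ccccc9)[C@@H](c3c(OCc9ccccc9)cc(OCc9ccccc9)c([C@@H](O)[C@H](OCc9ccccc9)C(=O)N(C)OC)c3OCC=C)[C@H]2OCc9ccccc9)cc1 | intermediate
44 | (2S,3R)-3-[2-(allyloxy)-4,6-bis(benzyloxy)-3-(MT-yl)phenyl]-2-(benzyloxy)-3-(tert-butyldimethylsilyloxy)-N-methoxy-N-methylpropanamide | O(Cc9ccccc9)c1ccc([C@H]2Oc3c(c(OCc9ccccc9)cc(OCc9ccccc9)c3[C@H]3c4c(OCc9ccccc9)cc(OCc9ccccc9)cc4O[C@@H](c4ccc(OCc9ccccc9)cc4)[C@H]3OCc9ccccc9)[C@@H](c3c(OCc9ccccc9)cc(OCc9ccccc9)c([C@@H](O[Si](C)(C)C(C)(C)C)[C@H](OCc9ccccc9)C(=O)N(C)OC)c3OCC=C)[C@H]2OCc9ccccc9)cc1 | intermediate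
45 | (2S,3R)-3-[2-(allyloxy)-4,6-bis(benzyloxy)-3-(MT-yl)phenyl]-2-(benzyloxy)-1-[4-(benzyloxy)phenyl]-3-(tert-butyldimethylsilyloxy)propan-1-one | O(Cc9ccccc9)c1ccc([C@H]2Oc3c(c(OCc9ccccc9)cc(OCc9ccccc9)c3[C@H]3c4c(OCc9ccccc9)cc(OCc9ccccc9)cc4O[C@@H](c4ccc(OCc9ccccc9)cc4)[C@H]3OCc9ccccc9)[C@@H](c3c(OCc9ccccc9)cc(OCc9ccccc9)c([C@@H](O[Si](C)(C)C(C)(C)C)[C@H](OCc9ccccc9)C(=O)c6ccc(OCc9ccccc9)cc6)c3OCC=C)[C@H]2OCc9ccccc9)cc1 | intermediate
46 | 1,2-anti-3-[2-(allyloxy)-4,6-bis(benzyloxy)-3-(MT-yl)phenyl]-2-(benzyloxy)-1-[4-(benzyloxy)phenyl]-3-(tert-butyldimethylsilyloxy)propan-1-ol (C2 and C3 as in 45) | O(Cc9ccccc9)c1ccc([C@H]2Oc3c(c(OCc9ccccc9)cc(OCc9ccccc9)c3[C@H]3c4c(OCc9ccccc9)cc(OCc9ccccc9)cc4O[C@@H](c4ccc(OCc9ccccc9)cc4)[C@H]3OCc9ccccc9)[C@@H](c3c(OCc9ccccc9)cc(OCc9ccccc9)c([C@@H](O[Si](C)(C)C(C)(C)C)[C@H](OCc9ccccc9)[C@H](O)c6ccc(OCc9ccccc9)cc6)c3OCC=C)[C@H]2OCc9ccccc9)cc1 | intermediate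
47 | 1,2-anti-2-(benzyloxy)-1-[4-(benzyloxy)phenyl]-3-[4,6-bis(benzyloxy)-2-hydroxy-3-(MT-yl)phenyl]-3-(tert-butyldimethylsilyloxy)propan-1-ol (C2 and C3 as in 45) | O(Cc9ccccc9)c1ccc([C@H]2Oc3c(c(OCc9ccccc9)cc(OCc9ccccc9)c3[C@H]3c4c(OCc9ccccc9)cc(OCc9ccccc9)cc4O[C@@H](c4ccc(OCc9ccccc9)cc4)[C@H]3OCc9ccccc9)[C@@H](c3c(OCc9ccccc9)cc(OCc9ccccc9)c([C@@H](O[Si](C)(C)C(C)(C)C)[C@H](OCc9ccccc9)[C@H](O)c6ccc(OCc9ccccc9)cc6)c3O)[C@H]2OCc9ccccc9)cc1 | intermediate
48 | (2S)-3,5,7-tris(benzyloxy)-2-[4-(benzyloxy)phenyl]-4-(tert-butyldimethylsilyloxy)-8-(MT-yl)chromane (2,3-cis-3,4-trans) | O(Cc9ccccc9)c1ccc([C@H]2Oc3c(c(OCc9ccccc9)cc(OCc9ccccc9)c3[C@H]3c4c(OCc9ccccc9)cc(OCc9ccccc9)cc4O[C@@H](c4ccc(OCc9ccccc9)cc4)[C@H]3OCc9ccccc9)[C@@H](c3c(OCc9ccccc9)cc(OCc9ccccc9)c4c3O[C@@H](c3ccc(OCc9ccccc9)cc3)[C@@H](OCc9ccccc9)[C@@H]4O[Si](C)(C)C(C)(C)C)[C@H]2OCc9ccccc9)cc1 | intermediate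
49 | (2S)-3,5,7-tris(benzyloxy)-2-[4-(benzyloxy)phenyl]-8-(MT-yl)chroman-4-ol (2,3-cis-3,4-trans) | O(Cc9ccccc9)c1ccc([C@H]2Oc3c(c(OCc9ccccc9)cc(OCc9ccccc9)c3[C@H]3c4c(OCc9ccccc9)cc(OCc9ccccc9)cc4O[C@@H](c4ccc(OCc9ccccc9)cc4)[C@H]3OCc9ccccc9)[C@@H](c3c(OCc9ccccc9)cc(OCc9ccccc9)c4c3O[C@@H](c3ccc(OCc9ccccc9)cc3)[C@@H](OCc9ccccc9)[C@@H]4O)[C@H]2OCc9ccccc9)cc1 | intermediate
50 | CNP0159291.1: unit B (2S,3S,4R)-2-(4-hydroxyphenyl)chromane-3,4,5,7-tetrol bearing at C8 the C4 of unit M [(2R,3R,4S)-2-(4-hydroxyphenyl)chromane-3,5,7-triol], which bears at C8 the C4 of unit T [(2S,3S,4R)-2-(4-hydroxyphenyl)chromane-3,5,7-triol] | Oc1ccc([C@H]2Oc3c(c(O)cc(O)c3[C@H]3c4c(O)cc(O)cc4O[C@@H](c4ccc(O)cc4)[C@H]3O)[C@@H](c3c(O)cc(O)c4c3O[C@@H](c3ccc(O)cc3)[C@@H](O)[C@@H]4O)[C@H]2O)cc1 | target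

**Totals and risks**

Total step count: 36. Longest linear sequence: 33 steps (1 to 50 through steps 1, 2, 4–14, 16–26 and 28–36; steps 3, 15 and 27 make the three imides off the main line).

Three steps most likely to fail:

- **Step 23 (ring C of unit M).** The silane may reduce the open-chain ketone before the hemiketal ionises, hydride delivery may lose its facial preference, or the acid may begin reductive opening of the benzylic O1–C2 bonds already present. Fallback: keto phenol 33 is reduced with Zn(BH4)2 in Et2O at −30 °C, through the chelate of the ketone and the 2-benzyloxy group, to the 1,2-anti alcohol F1. PPh3 and DIAD in toluene then close O1–C2 with inversion and return to 35. This replaces the cation by an SN2 closure, the pair of reactions used in steps 32 and 34.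

- **Step 34 (ring C of unit B).** The activated 4-benzyloxybenzylic alcohol may ionise, so that the ring closes on a cation and the inversion at C2 is lost, or it may eliminate. Fallback: the route is left at Weinreb amide 44. The allyl group is removed (Pd(PPh3)4, morpholine) to give the phenol F2, which is converted into the aryl triflate F3 (PhNTf2, K2CO3, DMF). i-Bu2AlH at −78 °C gives the aldehyde F4, and Grignard reagent 16 adds under chelation control as in step 9 to give the 1,2-syn alcohol F5. The conditions of step 11 then close O1–C8a and return to 48, so C2 is never a reacting centre.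

- **Step 20 (aryl ketone from the lactone).** The hemiketal may collapse early and take up a second Grignard equivalent, or the carbon next to the new ketone may epimerise. Fallback: lactone 30 is opened with Me(MeO)NH·HCl and AlMe3 to the Weinreb amide phenol F6. TBSCl and imidazole give the silyl ether F7, and reagent 16 then converts the amide into ketone 32, where the route resumes.

**Further compounds**

F1 | step 23 | 1,2-anti-2-(benzyloxy)-1-[4-(benzyloxy)phenyl]-3-[2,4-bis(benzyloxy)-6-(tert-butyldimethylsilyloxy)phenyl]-3-[4,6-bis(benzyloxy)-2-hydroxy-3-(T-yl)phenyl]propan-1-ol (C2 and C3 as in 33) | CC(C)(C)[Si](C)(C)Oc1cc(OCc9ccccc9)cc(OCc9ccccc9)c1[C@H](c5c(O)c([C@H]3c4c(OCc9ccccc9)cc(OCc9ccccc9)cc4O[C@@H](c4ccc(OCc9ccccc9)cc4)[C@H]3OCc9ccccc9)c(OCc9ccccc9)cc5OCc9ccccc9)[C@@H](OCc9ccccc9)[C@@H](O)c6ccc(OCc9ccccc9)cc6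
F2 | step 34 | (2S,3R)-2-(benzyloxy)-3-[4,6-bis(benzyloxy)-2-hydroxy-3-(MT-yl)phenyl]-3-(tert-butyldimethylsilyloxy)-N-methoxy-N-methylpropanamide | O(Cc9ccccc9)c1ccc([C@H]2Oc3c(c(OCc9ccccc9)cc(OCc9ccccc9)c3[C@H]3c4c(OCc9ccccc9)cc(OCc9ccccc9)cc4O[C@@H](c4ccc(OCc9ccccc9)cc4)[C@H]3OCc9ccccc9)[C@@H](c3c(OCc9ccccc9)cc(OCc9ccccc9)c([C@@H](O[Si](C)(C)C(C)(C)C)[C@H](OCc9ccccc9)C(=O)N(C)OC)c3O)[C@H]2OCc9ccccc9)cc1
F3 | step 34 | aryl trifluoromethanesulfonate of F2 | O(Cc9ccccc9)c1ccc([C@H]2Oc3c(c(OCc9ccccc9)cc(OCc9ccccc9)c3[C@H]3c4c(OCc9ccccc9)cc(OCc9ccccc9)cc4O[C@@H](c4ccc(OCc9ccccc9)cc4)[C@H]3OCc9ccccc9)[C@@H](c3c(OCc9ccccc9)cc(OCc9ccccc9)c([C@@H](O[Si](C)(C)C(C)(C)C)[C@H](OCc9ccccc9)C(=O)N(C)OC)c3OS(=O)(=O)C(F)(F)F)[C@H]2OCc9ccccc9)cc1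
F4 | step 34 | aldehyde from F3: (2S,3R)-2-(benzyloxy)-3-(tert-butyldimethylsilyloxy)-3-aryl-propanal with the aryl triflate retained | O(Cc9ccccc9)c1ccc([C@H]2Oc3c(c(OCc9ccccc9)cc(OCc9ccccc9)c3[C@H]3c4c(OCc9ccccc9)cc(OCc9ccccc9)cc4O[C@@H](c4ccc(OCc9ccccc9)cc4)[C@H]3OCc9ccccc9)[C@@H](c3c(OCc9ccccc9)cc(OCc9ccccc9)c([C@@H](O[Si](C)(C)C(C)(C)C)[C@H](OCc9ccccc9)C=O)c3OS(=O)(=O)C(F)(F)F)[C@H]2OCc9ccccc9)cc1
F5 | step 34 | 1,2-syn alcohol from F4 and 16 (C1 epimer of 47 at the carbinol, phenol as triflate) | O(Cc9ccccc9)c1ccc([C@H]2Oc3c(c(OCc9ccccc9)cc(OCc9ccccc9)c3[C@H]3c4c(OCc9ccccc9)cc(OCc9ccccc9)cc4O[C@@H](c4ccc(OCc9ccccc9)cc4)[C@H]3OCc9ccccc9)[C@@H](c3c(OCc9ccccc9)cc(OCc9ccccc9)c([C@@H](O[Si](C)(C)C(C)(C)C)[C@H](OCc9ccccc9)[C@@H](O)c6ccc(OCc9ccccc9)cc6)c3OS(=O)(=O)C(F)(F)F)[C@H]2OCc9ccccc9)cc1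
F6 | step 20 | (2R)-3-[2-(allyloxy)-4,6-bis(benzyloxy)-3-(T-yl)phenyl]-2-(benzyloxy)-3-[2,4-bis(benzyloxy)-6-hydroxyphenyl]-N-methoxy-N-methylpropanamide (C3 as C4 of 30) | Oc1cc(OCc9ccccc9)cc(OCc9ccccc9)c1[C@H](c5c(OCC=C)c([C@H]3c4c(OCc9ccccc9)cc(OCc9ccccc9)cc4O[C@@H](c4ccc(OCc9ccccc9)cc4)[C@H]3OCc9ccccc9)c(OCc9ccccc9)cc5OCc9ccccc9)[C@@H](OCc9ccccc9)C(=O)N(C)OC
F7 | step 20 | tert-butyldimethylsilyl ether of F6 at the phenol | CC(C)(C)[Si](C)(C)Oc1cc(OCc9ccccc9)cc(OCc9ccccc9)c1[C@H](c5c(OCC=C)c([C@H]3c4c(OCc9ccccc9)cc(OCc9ccccc9)cc4O[C@@H](c4ccc(OCc9ccccc9)cc4)[C@H]3OCc9ccccc9)c(OCc9ccccc9)cc5OCc9ccccc9)[C@@H](OCc9ccccc9)C(=O)N(C)OC
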